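## Retrosynthetic overview

- **Numbering (friedodrimane).** Ring A = C1-C2-C3-C4-C5-C10 and ring B = C5-C6-C7-C8-C9-C10. C4 bears the exocyclic methylene C11. C5, C8 and C9 each bear a methyl, and C9 also bears the CH2 that leads to the quinone. Ar = 2,3,5,6-tetramethoxyphenyl.
- **Enabling feature.** In ring A the unit C3H2-C4(=C11H2)-C5 (quaternary ring-fusion carbon) is the footprint of two successive ene reactions of an acyclic C5(Me)=C4(CH3)2 alkene. Its two C4 methyls are equivalent, so there is no E/Z problem. C10-C1-C2 is the footprint of an (E)-enal, with C10 as β-carbon and C2 as carbonyl carbon.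
- **Key disconnection.** Cutting C5-C10 (ring B, closed first) and C2-C3 (ring A, closed second, same flask) leads to acyclic dienal 19, which holds only the C8 and C9 stereocentres. The leftover C2-OH is deleted by Barton-McCombie reduction.
- **Dienal 19.** It comes from cross metathesis (C1=C10), vinylcuprate/tosylate coupling (C5-C6) and lactol methylenation of a δ-lactone. In that lactone C9 is quaternised with MeI and then ArCH2Br, anti to C8-Me. C8 comes from methyl hydrogen (R)-3-methylglutarate.
- **Quinone ring last.** The tetramethoxyarene is oxidised with CAN to the 2,5-dimethoxyquinone, which is saponified regioselectively.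

Key step: step 11

Remark: the anomeric centre of 12 and the carbinol centre C2 of 21 and 22 are left undefined in name and SMILES, because both epimers converge on the next defined compound.

## Route

Step 1
Reactants: 1 1,2,4,5-tetramethoxybenzene
Product: 3 (2,3,5,6-tetramethoxyphenyl)methanol, via 2,3,5,6-tetramethoxyphenyllithium 2 (not isolated)
Conditions: n-BuLi, TMEDA, THF, 0 °C; (CH2O)n, 0 °C to rt; aq NH4Cl
Reagents that add atoms: formaldehyde (as paraformaldehyde) C=O
Why: Directed ortho-lithiation takes place between two methoxy groups (the two free ring positions are equivalent) and the aryllithium is hydroxymethylated by formaldehyde.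

Step 2
Reactants: 3 (2,3,5,6-tetramethoxyphenyl)methanol
Product: 4 3-(bromomethyl)-1,2,4,5-tetramethoxybenzene
Conditions: PBr3, Et2O, 0 °C; used without storage
Reagents that add atoms: phosphorus tribromide BrP(Br)Br
Why: Bromination of an activated benzylic alcohol through its phosphite ester (SN2) should leave the aryl methyl ethers untouched at 0 °C.

Step 3
Reactants: 5 (3R)-5-methoxy-3-methyl-5-oxopentanoic acid (methyl hydrogen (R)-3-methylglutarate)
Product: 7 (4S)-4-methyloxan-2-one, via (3S)-5-hydroxy-3-methylpentanoic acid 6 (not isolated)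
Conditions: LiH (1 equiv), THF, 0 °C; LiBH4, THF, reflux; 2 M HCl; cat. TsOH, PhH, reflux
Reagents that add atoms: none
Why: Chemoselective borohydride reduction of the ester beside the inert lithium carboxylate, then acid lactonisation, leaves the stereocentre (future C8) untouched, and its descriptor changes from R to S only because the ranking of the two arms is exchanged.

Step 4
Reactants: 7 (4S)-4-methyloxan-2-one
Product: 9 (3R,4S)-3,4-dimethyloxan-2-one, via lithium (4S)-4-methyl-5,6-dihydro-4H-pyran-2-olate 8 (not isolated)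
Conditions: LDA, THF, -78 °C; MeI, -78 to -40 °C
Reagents that add atoms: iodomethane CI
Why: Lactone enolate alkylation should bring the methyl in anti to the C4 methyl, and the new centre is planarised again in step 5, so its configuration is of no consequence.

Step 5
Reactants: 9 (3R,4S)-3,4-dimethyloxan-2-one; 4 3-(bromomethyl)-1,2,4,5-tetramethoxybenzene
Product: 11 (3R,4S)-3,4-dimethyl-3-[(2,3,5,6-tetramethoxyphenyl)methyl]oxan-2-one, via lithium (4S)-3,4-dimethyl-5,6-dihydro-4H-pyran-2-olate 10 (not isolated)
Conditions: LDA, THF-DMPU, -78 °C; 4, -78 to -20 °C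
Reagents that add atoms: none
Why: In this enolate alkylation the C8 methyl turns pseudoaxial to escape A(1,2) strain with the enolate methyl, so the reactive benzylic bromide should enter from the opposite face and set quaternary C9 with CH2Ar trans and C9-Me cis to C8-Me.

Step 6
Reactants: 11 (3R,4S)-3,4-dimethyl-3-[(2,3,5,6-tetramethoxyphenyl)methyl]oxan-2-one
Product: 12 (3R,4S)-3,4-dimethyl-3-[(2,3,5,6-tetramethoxyphenyl)methyl]oxan-2-ol
Conditions: DIBAL-H, CH2Cl2, -78 °C; Rochelle salt
Reagents that add atoms: none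
Why: Partial reduction of a lactone with DIBAL-H stops at the lactol stage at -78 °C, helped here by the neopentyl environment of the carbonyl group.

Step 7
Reactants: 12 (3R,4S)-3,4-dimethyl-3-[(2,3,5,6-tetramethoxyphenyl)methyl]oxan-2-ol
Product: 13 (3S,4S)-3,4-dimethyl-4-[(2,3,5,6-tetramethoxyphenyl)methyl]hex-5-en-1-ol
Conditions: Ph3PCH3Br, KOtBu (excess), THF, 0 °C to reflux
Reagents that add atoms: methyltriphenylphosphonium bromide C[P+](c1ccccc1)(c1ccccc1)c1ccccc1.[Br-]
Why: Wittig methylenation of a lactol, which reacts through its ring-opened tautomer, uses the smallest and most reactive ylide and touches no stereocentre (the C9 descriptor changes by ranking only).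

Step 8
Reactants: 13 (3S,4S)-3,4-dimethyl-4-[(2,3,5,6-tetramethoxyphenyl)methyl]hex-5-en-1-ol
Product: 14 (3S,4S)-3,4-dimethyl-4-[(2,3,5,6-tetramethoxyphenyl)methyl]hex-5-en-1-yl 4-methylbenzenesulfonate
Conditions: TsCl, Et3N, cat. DMAP, CH2Cl2, 0 °C to rt
Reagents that add atoms: 4-toluenesulfonyl chloride Cc1ccc(cc1)S(=O)(=O)Cl
Why: Sulfonylation of an unhindered primary alcohol gives a leaving group that reacts with cuprates by a polar SN2 path, which avoids radical cyclisation onto the vinyl group.

Step 9
Reactants: 14 (3S,4S)-3,4-dimethyl-4-[(2,3,5,6-tetramethoxyphenyl)methyl]hex-5-en-1-yl 4-methylbenzenesulfonate; 15 2-bromo-3-methylbut-2-ene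
Product: 18 (3S,4S)-3,4,7,8-tetramethyl-3-[(2,3,5,6-tetramethoxyphenyl)methyl]nona-1,7-diene, via 3-methylbut-2-en-2-yllithium 16 (not isolated), via lithium bis(3-methylbut-2-en-2-yl)cuprate 17 (not isolated)
Conditions: 15, t-BuLi (2 equiv per 15), Et2O, -78 °C; CuI, -40 °C; 14, -20 to 0 °C; aq NH4Cl
Reagents that add atoms: none
Why: Corey-House type SN2 coupling of a Gilman vinylcuprate with a primary tosylate forms C5-C6 and installs the tetrasubstituted alkene, which has no geometry to lose because its terminus carries two methyls.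

Step 10
Reactants: 18 (3S,4S)-3,4,7,8-tetramethyl-3-[(2,3,5,6-tetramethoxyphenyl)methyl]nona-1,7-diene
Product: 19 (2E,4R,5S)-4,5,8,9-tetramethyl-4-[(2,3,5,6-tetramethoxyphenyl)methyl]deca-2,8-dienal
Conditions: crotonaldehyde (excess), Hoveyda-Grubbs II (10 mol %), toluene, 60 °C
Reagents that add atoms: (E)-crotonaldehyde C/C=C/C=O
Why: Olefin cross metathesis between a vinyl group on a quaternary carbon (slow to homodimerise) and an enal partner should give the (E)-enal under thermodynamic control, while the tetrasubstituted alkene is a spectator towards ruthenium alkylidenes.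

Step 11
Reactants: 19 (2E,4R,5S)-4,5,8,9-tetramethyl-4-[(2,3,5,6-tetramethoxyphenyl)methyl]deca-2,8-dienal
Product: 21 (4aS,7S,8R,8aS)-4a,7,8-trimethyl-4-methylidene-8-[(2,3,5,6-tetramethoxyphenyl)methyl]decahydronaphthalen-2-ol, via isopropenyl aldehyde 20 (not isolated)
Conditions: Me2AlCl (3.5 equiv), CH2Cl2 (0.01 M), -78 to 0 °C; aq HCl
Reagents that add atoms: none
Why: Proposed new method: Me2AlCl activates the enal of 19 so that C5 of the tetrasubstituted alkene attacks the β-carbon C10 (conjugate ene reaction, concerted or through a C4 cation/aluminium enolate pair) while a hydrogen of one C4 methyl passes to C1 to give isopropenyl aldehyde 20, whose still complexed C2 aldehyde is then attacked by the new =CH2 terminus (it becomes C3) in a type II carbonyl-ene reaction in which the second C4 methyl gives a hydrogen to oxygen and becomes the exocyclic methylene C11. The closest known reaction types are the intermolecular alkylaluminium-halide-promoted double ene (formal 3+3) annulation of acrolein-type enals with tri- and tetrasubstituted alkenes, the Lewis-acid ene cyclisation of 1,7-dienes with activated enophiles to trans-1,2-disubstituted cyclohexanes and the type II ene closure of 5-methylhex-5-enals to 3-methylenecyclohexanols; new is that both events are tethered in one acyclic chain and that C5 becomes quaternary next to the neopentyl C10. Ring B closes first, 6-exo-trig at C10 with C1 and the developing cationic C4 both outside the ring, and ring A closes second, 6-exo-trig at the C2 carbonyl with the C3=C4 ene bond inside the forming ring (type II). C5 and C10 are both set in the first closure by a chair transition state biased by C8 and C9: C8-Me and the larger C9 substituent (CH2Ar) sit equatorial, C9-Me axial, and the enal arm on C10 and the bulky isopropylidene carbon C4 on C5 take equatorial sites, so that C5-Me ends axial on the face of C9-Me and C10-H axial on the opposite face (5S,10S, trans fusion), the alternative with C4 axial suffering a much worse 1,3-diaxial clash with C9-Me, while the C2 carbinol centre is uncontrolled and is deleted in steps 12 and 13. The step needs 1,4- before 1,2-attack, C5 rather than C4 as bonding carbon and a single alkene isomer: direct attack on C2 would need an eight- or nine-membered ring, bonding through C4 a seven-membered ring, the C4 cation has only its two equivalent methyls to lose hydrogen from, and the sole free arene position lies para to the tether and cannot reach the cation. Cyclobutane or dihydropyran collapse of the ion pair is reversible under the Lewis acid, whereas the final alcohol complex loses methane to an aluminium alkoxide, which makes the sequence irreversible and keeps the medium free of protons that could move the exocyclic double bond.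

Step 12
Reactants: 21 (4aS,7S,8R,8aS)-4a,7,8-trimethyl-4-methylidene-8-[(2,3,5,6-tetramethoxyphenyl)methyl]decahydronaphthalen-2-ol
Product: 22 O-{(4aS,7S,8R,8aS)-4a,7,8-trimethyl-4-methylidene-8-[(2,3,5,6-tetramethoxyphenyl)methyl]decahydronaphthalen-2-yl} 1H-imidazole-1-carbothioate
Conditions: 1,1'-thiocarbonyldiimidazole, cat. DMAP, ClCH2CH2Cl, reflux
Reagents that add atoms: 1,1'-thiocarbonyldiimidazole S=C(n1ccnc1)n1ccnc1
Why: Thioacylation of the unhindered secondary C2 alcohol under neutral conditions (first half of the Barton-McCombie deoxygenation) leaves the exocyclic alkene and the aryl ethers alone.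

Step 13
Reactants: 22 O-{(4aS,7S,8R,8aS)-4a,7,8-trimethyl-4-methylidene-8-[(2,3,5,6-tetramethoxyphenyl)methyl]decahydronaphthalen-2-yl} 1H-imidazole-1-carbothioate
Product: 23 1,2,4,5-tetramethoxy-3-{[(1R,2S,4aS,8aS)-1,2,4a-trimethyl-5-methylidenedecahydronaphthalen-1-yl]methyl}benzene
Conditions: Bu3SnH, cat. AIBN, toluene, reflux
Reagents that add atoms: none
Why: Barton-McCombie reduction replaces C2-O by C2-H through a secondary radical whose 3-exo addition to the homoallylic C4=C11 bond is reversible and unproductive, so that hydrogen transfer from the stannane should prevail.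

Step 14
Reactants: 23 1,2,4,5-tetramethoxy-3-{[(1R,2S,4aS,8aS)-1,2,4a-trimethyl-5-methylidenedecahydronaphthalen-1-yl]methyl}benzene
Product: 24 2,5-dimethoxy-3-{[(1R,2S,4aS,8aS)-1,2,4a-trimethyl-5-methylidenedecahydronaphthalen-1-yl]methyl}cyclohexa-2,5-diene-1,4-dione
Conditions: (NH4)2Ce(NO3)6, MeCN-H2O, 0 °C
Reagents that add atoms: water O
Why: CAN oxidative demethylation of a hydroquinone dimethyl ether gives one p-quinone, because the local mirror symmetry of the arene makes both para pairs of methoxy groups lead to the same product, and the isolated alkene is much harder to oxidise than the arene.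

Step 15
Reactants: 24 2,5-dimethoxy-3-{[(1R,2S,4aS,8aS)-1,2,4a-trimethyl-5-methylidenedecahydronaphthalen-1-yl]methyl}cyclohexa-2,5-diene-1,4-dione
Product: 25 ilimaquinone
Conditions: KOH (aq), MeOH-THF, rt; 1 M HCl
Reagents that add atoms: potassium hydroxide [K+].[OH-]
Why: Addition-elimination (saponification of a vinylogous ester) should take the methoxy group beside the alkyl chain, which is twisted out of conjugation and therefore the more electrophilic site, and the quinone anion so formed resists a second attack.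

## Compound list

1 | 1,2,4,5-tetramethoxybenzene | COc1cc(OC)c(OC)cc1OC | starting material
2 | 2,3,5,6-tetramethoxyphenyllithium | [Li]c1c(OC)c(OC)cc(OC)c1OC | intermediate
3 | (2,3,5,6-tetramethoxyphenyl)methanol | OCc1c(OC)c(OC)cc(OC)c1OC | intermediate
4 | 3-(bromomethyl)-1,2,4,5-tetramethoxybenzene | BrCc1c(OC)c(OC)cc(OC)c1OC | intermediate
5 | (3R)-5-methoxy-3-methyl-5-oxopentanoic acid | COC(=O)C[C@H](C)CC(=O)O | starting material
6 | (3S)-5-hydroxy-3-methylpentanoic acid | OCC[C@H](C)CC(=O)O | intermediate
7 | (4S)-4-methyloxan-2-one | O=C1C[C@@H](C)CCO1 | intermediate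
8 | lithium (4S)-4-methyl-5,6-dihydro-4H-pyran-2-olate | [Li+].[O-]C1=C[C@@H](C)CCO1 | intermediate
9 | (3R,4S)-3,4-dimethyloxan-2-one (trans) | O=C1[C@H](C)[C@@H](C)CCO1 | intermediate
10 | lithium (4S)-3,4-dimethyl-5,6-dihydro-4H-pyran-2-olate | [Li+].[O-]C1=C(C)[C@@H](C)CCO1 | intermediate
11 | (3R,4S)-3,4-dimethyl-3-[(2,3,5,6-tetramethoxyphenyl)methyl]oxan-2-one | O=C1[C@](C)(Cc2c(OC)c(OC)cc(OC)c2OC)[C@@H](C)CCO1 | intermediate
12 | (3R,4S)-3,4-dimethyl-3-[(2,3,5,6-tetramethoxyphenyl)methyl]oxan-2-ol (both anomers) | OC1[C@](C)(Cc2c(OC)c(OC)cc(OC)c2OC)[C@@H](C)CCO1 | intermediate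
13 | (3S,4S)-3,4-dimethyl-4-[(2,3,5,6-tetramethoxyphenyl)methyl]hex-5-en-1-ol | C=C[C@](C)(Cc1c(OC)c(OC)cc(OC)c1OC)[C@@H](C)CCO | intermediate
14 | (3S,4S)-3,4-dimethyl-4-[(2,3,5,6-tetramethoxyphenyl)methyl]hex-5-en-1-yl 4-methylbenzenesulfonate | C=C[C@](C)(Cc1c(OC)c(OC)cc(OC)c1OC)[C@@H](C)CCOS(=O)(=O)c1ccc(C)cc1 | intermediate
15 | 2-bromo-3-methylbut-2-ene | CC(C)=C(C)Br | starting material
16 | 3-methylbut-2-en-2-yllithium | [Li]C(C)=C(C)C | intermediate
17 | lithium bis(3-methylbut-2-en-2-yl)cuprate | [Li+].CC(C)=C(C)[Cu-]C(C)=C(C)C | intermediate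
18 | (3S,4S)-3,4,7,8-tetramethyl-3-[(2,3,5,6-tetramethoxyphenyl)methyl]nona-1,7-diene | C=C[C@](C)(Cc1c(OC)c(OC)cc(OC)c1OC)[C@@H](C)CCC(C)=C(C)C | intermediate
19 | (2E,4R,5S)-4,5,8,9-tetramethyl-4-[(2,3,5,6-tetramethoxyphenyl)methyl]deca-2,8-dienal | O=C/C=C/[C@](C)(Cc1c(OC)c(OC)cc(OC)c1OC)[C@@H](C)CCC(C)=C(C)C | intermediate
20 | 2-{(1S,2R,3S,6S)-2,3,6-trimethyl-6-(prop-1-en-2-yl)-2-[(2,3,5,6-tetramethoxyphenyl)methyl]cyclohexyl}acetaldehyde | O=CC[C@H]1[C@](C)(Cc2c(OC)c(OC)cc(OC)c2OC)[C@@H](C)CC[C@]1(C)C(C)=C | intermediate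
21 | (4aS,7S,8R,8aS)-4a,7,8-trimethyl-4-methylidene-8-[(2,3,5,6-tetramethoxyphenyl)methyl]decahydronaphthalen-2-ol (both C2 epimers) | C=C1CC(O)C[C@H]2[C@](C)(Cc3c(OC)c(OC)cc(OC)c3OC)[C@@H](C)CC[C@]12C | intermediate
22 | O-{(4aS,7S,8R,8aS)-4a,7,8-trimethyl-4-methylidene-8-[(2,3,5,6-tetramethoxyphenyl)methyl]decahydronaphthalen-2-yl} 1H-imidazole-1-carbothioate (both C2 epimers) | C=C1CC(OC(=S)n3ccnc3)C[C@H]2[C@](C)(Cc3c(OC)c(OC)cc(OC)c3OC)[C@@H](C)CC[C@]12C | intermediate
23 | 1,2,4,5-tetramethoxy-3-{[(1R,2S,4aS,8aS)-1,2,4a-trimethyl-5-methylidenedecahydronaphthalen-1-yl]methyl}benzene | C=C1CCC[C@H]2[C@](C)(Cc3c(OC)c(OC)cc(OC)c3OC)[C@@H](C)CC[C@]12C | intermediate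
24 | 2,5-dimethoxy-3-{[(1R,2S,4aS,8aS)-1,2,4a-trimethyl-5-methylidenedecahydronaphthalen-1-yl]methyl}cyclohexa-2,5-diene-1,4-dione | C=C1CCC[C@H]2[C@](C)(CC3=C(OC)C(=O)C=C(OC)C3=O)[C@@H](C)CC[C@]12C | intermediate
25 | ilimaquinone, 2-hydroxy-5-methoxy-3-{[(1R,2S,4aS,8aS)-1,2,4a-trimethyl-5-methylidenedecahydronaphthalen-1-yl]methyl}cyclohexa-2,5-diene-1,4-dione | C=C1CCC[C@H]2[C@](C)(CC3=C(O)C(=O)C=C(OC)C3=O)[C@@H](C)CC[C@]12C | target

## Step count

- Total step count: 15.
- Longest linear sequence: 13 steps (steps 3 to 15, from 5).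

## Steps most likely to fail

**1. Step 11.**
- What may go wrong: the tetrasubstituted alkene may be too weak a nucleophile for the neopentyl β-carbon C10. Methyl transfer from aluminium to the aldehyde, oligomerisation or poor discrimination between the chair transition states could then overtake the double ring closure.
- Fallback: it sets out from 14 and comes back at 21. It splits the event into two known reactions and raises the nucleophilicity with silicon. Kumada-Corriu mono-coupling of commercial (E)-2,3-dibromobut-2-ene with Me3SiCH2MgCl (Pd(PPh3)4, THF) should give (E)-(3-bromo-2-methylbut-2-en-1-yl)trimethylsilane F1. This is lithiated (t-BuLi) and cuprated (CuI) to lithium bis[(E)-3-methyl-4-(trimethylsilyl)but-2-en-2-yl]cuprate F2. Displacement of the tosylate of 14 gives trimethyl{(2E,6S,7S)-2,3,6,7-tetramethyl-7-[(2,3,5,6-tetramethoxyphenyl)methyl]nona-2,8-dien-1-yl}silane F3. Cross metathesis with crotonaldehyde gives (2E,4R,5S,8E)-4,5,8,9-tetramethyl-4-[(2,3,5,6-tetramethoxyphenyl)methyl]-10-(trimethylsilyl)deca-2,8-dienal F4. An intramolecular Hosomi-Sakurai conjugate addition (TiCl4 or EtAlCl2, CH2Cl2, -78 °C) forms C5-C10 with loss of silicon and gives aldehyde 20, which is isolated here. A separate Me2AlCl type II carbonyl-ene reaction then closes ring A to 21.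

**2. Step 10.**
- What may go wrong: the ruthenium alkylidene may fail to engage the vinyl group, which is flanked by the quaternary C9, the branched C8 and the ortho-disubstituted benzyl group. Catalyst decay and self-metathesis of crotonaldehyde would then consume the reagents.
- Fallback: it sets out from 12 and comes back at 19. It brings in the two enal carbons by olefination before the chain is completed. A Wittig reaction of 12 with the ylide of (1,3-dioxolan-2-ylmethyl)triphenylphosphonium bromide (KOtBu, THF) should give (3S,4R)-6-(1,3-dioxolan-2-yl)-3,4-dimethyl-4-[(2,3,5,6-tetramethoxyphenyl)methyl]hex-5-en-1-ol F5 as an E/Z mixture. Tosylation gives its 4-methylbenzenesulfonate F6. Cuprate 17 displaces the tosylate to give 2-{(3R,4S)-3,4,7,8-tetramethyl-3-[(2,3,5,6-tetramethoxyphenyl)methyl]nona-1,7-dien-1-yl}-1,3-dioxolane F7. Mild hydrolysis (PPTS, aqueous acetone) unmasks the aldehyde and equilibrates the double bond to the (E)-enal 19.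

**3. Step 15.**
- What may go wrong: hydroxide may attack the unhindered vinylogous ester next to the ring C-H, or both methoxy groups, so that regiocontrol is lost.
- Fallback: it sets out from 24 and comes back at 25. It gives up selective cleavage in favour of selective formation. Exhaustive hydrolysis (excess aqueous NaOH, THF, then acid) should give 2,5-dihydroxy-3-{[(1R,2S,4aS,8aS)-1,2,4a-trimethyl-5-methylidenedecahydronaphthalen-1-yl]methyl}cyclohexa-2,5-diene-1,4-dione F8. A vinylogous Fischer-type esterification (MeOH, cat. PPTS, 40 °C) should then methylate only the hydroxyl beside the ring C-H, because addition of methanol next to the alkyl chain is sterically blocked. The acid is too weak to move the exocyclic alkene.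

## Further compounds

F1 | step 11 | (E)-(3-bromo-2-methylbut-2-en-1-yl)trimethylsilane | C[Si](C)(C)C/C(C)=C(C)/Br
F2 | step 11 | lithium bis[(E)-3-methyl-4-(trimethylsilyl)but-2-en-2-yl]cuprate | [Li+].C[Si](C)(C)C/C(C)=C(C)/[Cu-]/C(C)=C(C)/C[Si](C)(C)C
F3 | step 11 | trimethyl{(2E,6S,7S)-2,3,6,7-tetramethyl-7-[(2,3,5,6-tetramethoxyphenyl)methyl]nona-2,8-dien-1-yl}silane | C=C[C@](C)(Cc1c(OC)c(OC)cc(OC)c1OC)[C@@H](C)CC/C(C)=C(C)/C[Si](C)(C)C
F4 | step 11 | (2E,4R,5S,8E)-4,5,8,9-tetramethyl-4-[(2,3,5,6-tetramethoxyphenyl)methyl]-10-(trimethylsilyl)deca-2,8-dienal | O=C/C=C/[C@](C)(Cc1c(OC)c(OC)cc(OC)c1OC)[C@@H](C)CC/C(C)=C(C)/C[Si](C)(C)C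
F5 | step 10 | (3S,4R)-6-(1,3-dioxolan-2-yl)-3,4-dimethyl-4-[(2,3,5,6-tetramethoxyphenyl)methyl]hex-5-en-1-ol (E/Z) | O1CCOC1C=C[C@](C)(Cc2c(OC)c(OC)cc(OC)c2OC)[C@@H](C)CCO
F6 | step 10 | (3S,4R)-6-(1,3-dioxolan-2-yl)-3,4-dimethyl-4-[(2,3,5,6-tetramethoxyphenyl)methyl]hex-5-en-1-yl 4-methylbenzenesulfonate (E/Z) | O1CCOC1C=C[C@](C)(Cc2c(OC)c(OC)cc(OC)c2OC)[C@@H](C)CCOS(=O)(=O)c2ccc(C)cc2
F7 | step 10 | 2-{(3R,4S)-3,4,7,8-tetramethyl-3-[(2,3,5,6-tetramethoxyphenyl)methyl]nona-1,7-dien-1-yl}-1,3-dioxolane (E/Z) | O1CCOC1C=C[C@](C)(Cc2c(OC)c(OC)cc(OC)c2OC)[C@@H](C)CCC(C)=C(C)C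
F8 | step 15 | 2,5-dihydroxy-3-{[(1R,2S,4aS,8aS)-1,2,4a-trimethyl-5-methylidenedecahydronaphthalen-1-yl]methyl}cyclohexa-2,5-diene-1,4-dione | C=C1CCC[C@H]2[C@](C)(CC3=C(O)C(=O)C=C(O)C3=O)[C@@H](C)CC[C@]12C
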